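## Retrosynthetic overview

1. Target ⇒ naphthazarin diol + (R)-2-methylbutanoic acid: a last-step Steglich esterification of the secondary allylic alcohol. The acid comes from Evans methylation of an N-butanoyl oxazolidinone.
2. Naphthazarin diol ⇒ silyl-protected (R)-allylic alcohol on 1,4,5,8-tetramethoxynaphthalene. The four phenol methyl ethers are removed by two oxidative demethylations with (NH4)2Ce(NO3)6, separated by a reductive acetylation.
3. (R)-Allylic alcohol ⇒ (E)-aryl enone by CBS reduction ⇒ key C–C bond by directed aldol addition of 2-acetyl-1,4,5,8-tetramethoxynaphthalene to 2-(silyloxy)-2-methylpropanal, then dehydration.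
4. No ring is built: the naphthalene core is bought intact as 1,5-dihydroxynaphthalene. Only its oxidation level changes, the unsubstituted ring going to the quinone first and the side-chain ring second.

Assumption: the two naphthazarin tautomers are one compound, written as in the target SMILES with the side chain on the quinone ring.

## Route

Step 1
Reactants: 1 1,5-dihydroxynaphthalene
Product: 2 1,5-dimethoxynaphthalene
Conditions: Me2SO4, K2CO3, acetone, reflux
Reagents that add atoms: dimethyl sulfate COS(=O)(=O)OC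
Why: Williamson-type O-methylation of both naphthols is high-yielding and creates no stereocentre.

Step 2
Reactants: 2 1,5-dimethoxynaphthalene
Product: 3 4,8-dibromo-1,5-dimethoxynaphthalene
Conditions: NBS (2.1 equiv), MeCN, rt
Reagents that add atoms: N-bromosuccinimide O=C1CCC(=O)N1Br
Why: Electrophilic aromatic bromination goes para to each methoxy group, the most activated positions.

Step 3
Reactants: 3 4,8-dibromo-1,5-dimethoxynaphthalene
Product: 4 1,4,5,8-tetramethoxynaphthalene
Conditions: NaOMe, CuI (20 mol %), DMF/MeOH, reflux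
Reagents that add atoms: sodium methoxide C[O-].[Na+]
Why: Copper-catalysed Ullmann-type methoxylation replaces both aryl bromides by methoxide.

Step 4
Reactants: 4 1,4,5,8-tetramethoxynaphthalene
Product: 6 1,4,5,8-tetramethoxynaphthalene-2-carbaldehyde, via iminium chloride 5 (not isolated)
Conditions: POCl3, DMF, CHCl3, reflux; then ice-water
Reagents that add atoms: N,N-dimethylformamide CN(C)C=O; water O
Why: Vilsmeier–Haack formylation of the electron-rich arene stops at mono-substitution because the iminium group deactivates the ring, and all four free positions are equivalent.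

Step 5
Reactants: 6 1,4,5,8-tetramethoxynaphthalene-2-carbaldehyde
Product: 7 racemic 1-(1,4,5,8-tetramethoxynaphthalen-2-yl)ethan-1-ol
Conditions: MeMgBr, THF, 0 °C; aq. NH4Cl
Reagents that add atoms: methylmagnesium bromide C[Mg]Br
Why: Grignard 1,2-addition gives the benzylic alcohol as a racemate, which does not matter because the carbinol is oxidised in step 6.

Step 6
Reactants: 7 racemic 1-(1,4,5,8-tetramethoxynaphthalen-2-yl)ethan-1-ol
Product: 8 1-(1,4,5,8-tetramethoxynaphthalen-2-yl)ethan-1-one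
Conditions: Dess–Martin periodinane, CH2Cl2, 0 °C to rt
Reagents that add atoms: none
Why: Dess–Martin oxidation turns the benzylic alcohol into the aryl methyl ketone under mild conditions that spare the electron-rich ring.

Step 7
Reactants: 9 methyl 2-hydroxy-2-methylpropanoate
Product: 10 methyl 2-[(tert-butyldimethylsilyl)oxy]-2-methylpropanoate (tert-butyldimethylsilyl = TBS below)
Conditions: TBSOTf, 2,6-lutidine, CH2Cl2, 0 °C to rt
Reagents that add atoms: tert-butyldimethylsilyl trifluoromethanesulfonate CC(C)(C)[Si](C)(C)OS(=O)(=O)C(F)(F)F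
Why: Silylation with the silyl triflate and a hindered pyridine base is the standard protection of a tertiary alcohol.

Step 8
Reactants: 10 methyl 2-[(TBS)oxy]-2-methylpropanoate
Product: 11 2-[(TBS)oxy]-2-methylpropanal
Conditions: i-Bu2AlH (1.1 equiv), CH2Cl2, −78 °C; then aq. potassium sodium tartrate (KNaC4H4O6)
Reagents that add atoms: none
Why: Partial ester reduction stops at the aldehyde because the α-silyloxy aluminium hemiacetal is stable at −78 °C until the quench.

Step 9
Reactants: 8 1-(1,4,5,8-tetramethoxynaphthalen-2-yl)ethan-1-one; 11 2-[(TBS)oxy]-2-methylpropanal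
Product: 12 racemic 4-[(TBS)oxy]-3-hydroxy-4-methyl-1-(1,4,5,8-tetramethoxynaphthalen-2-yl)pentan-1-one
Conditions: LiN(iPr)2, THF, −78 °C; then 11, −78 °C, 1 h; AcOH quench at −78 °C
Reagents that add atoms: none
Why: In this directed crossed aldol addition the preformed lithium enolate of 8 adds to the non-enolisable aldehyde 11, so only one cross-product can form, and the new carbinol centre is racemic and is removed in step 10.

Step 10
Reactants: 12 racemic 4-[(TBS)oxy]-3-hydroxy-4-methyl-1-(1,4,5,8-tetramethoxynaphthalen-2-yl)pentan-1-one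
Product: 14 (2E)-4-[(TBS)oxy]-4-methyl-1-(1,4,5,8-tetramethoxynaphthalen-2-yl)pent-2-en-1-one, via β-mesyloxy ketone 13 (not isolated)
Conditions: MsCl, Et3N, CH2Cl2, 0 °C; then DBU, 0 °C to rt
Reagents that add atoms: none
Why: Mesylation followed by E1cB elimination completes the aldol condensation and gives the conjugated enone as the thermodynamically favoured (E)-isomer.

Step 11
Reactants: 14 (2E)-4-[(TBS)oxy]-4-methyl-1-(1,4,5,8-tetramethoxynaphthalen-2-yl)pent-2-en-1-one
Product: 15 (1R,2E)-4-[(TBS)oxy]-4-methyl-1-(1,4,5,8-tetramethoxynaphthalen-2-yl)pent-2-en-1-ol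
Conditions: (S)-Me-CBS catalyst [(S)-1-methyl-3,3-diphenyltetrahydro-1H,3H-pyrrolo[1,2-c][1,3,2]oxazaborole] (0.5 equiv), BH3·SMe2, THF, −30 °C, slow addition of 14; MeOH quench, NaHCO3 work-up
Reagents that add atoms: none
Why: In this Corey–Bakshi–Shibata reduction the ortho-substituted naphthyl group should act as the large substituent and the slim (E)-alkenyl group as the small one, so the (S)-catalyst should give the (R)-carbinol, just as it gives (R)-1-phenylethanol from acetophenone.

Step 12
Reactants: 15 (1R,2E)-4-[(TBS)oxy]-4-methyl-1-(1,4,5,8-tetramethoxynaphthalen-2-yl)pent-2-en-1-ol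
Product: 16 2-[(1R,2E)-1,4-bis[(TBS)oxy]-4-methylpent-2-en-1-yl]-1,4,5,8-tetramethoxynaphthalene
Conditions: TBSCl, imidazole, DMF, rt
Reagents that add atoms: tert-butyldimethylsilyl chloride CC(C)(C)[Si](C)(C)Cl
Why: Silyl ether formation masks the acid-labile benzylic-allylic alcohol as a poor leaving group before the acidic oxidations and breaks no bond at the stereocentre.

Step 13
Reactants: 16 2-[(1R,2E)-1,4-bis[(TBS)oxy]-4-methylpent-2-en-1-yl]-1,4,5,8-tetramethoxynaphthalene
Product: 17 6-[(1R,2E)-1,4-bis[(TBS)oxy]-4-methylpent-2-en-1-yl]-5,8-dimethoxynaphthalene-1,4-dione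
Conditions: (NH4)2Ce(NO3)6 (2.5 equiv), MeCN/H2O 3:1, 0 °C, 15 min
Reagents that add atoms: water O
Why: Oxidative demethylation by tetravalent cerium turns one para-dimethoxy ring into a quinone with oxygen from water, the bulky non-coordinating silyloxyalkyl group should steer it to the unsubstituted ring, and the new quinone protects the other ring from further oxidation (any regioisomeric quinone is removed by chromatography).

Step 14
Reactants: 17 6-[(1R,2E)-1,4-bis[(TBS)oxy]-4-methylpent-2-en-1-yl]-5,8-dimethoxynaphthalene-1,4-dione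
Product: 19 6-[(1R,2E)-1,4-bis[(TBS)oxy]-4-methylpent-2-en-1-yl]-5,8-dimethoxynaphthalene-1,4-diyl diacetate, via hydroquinone 18 (not isolated)
Conditions: Na2S2O4, EtOAc/H2O, rt; then Ac2O, pyridine, 4-(dimethylamino)pyridine (DMAP, cat.), CH2Cl2, 0 °C to rt, under N2
Reagents that add atoms: acetic anhydride CC(=O)OC(C)=O
Why: Dithionite reduction of the quinone and immediate O-acetylation turn the oxidised ring into an electron-poor diacetate that is inert to the next oxidation.

Step 15
Reactants: 19 6-[(1R,2E)-1,4-bis[(TBS)oxy]-4-methylpent-2-en-1-yl]-5,8-dimethoxynaphthalene-1,4-diyl diacetate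
Product: 20 2-[(1R,2E)-1,4-bis[(TBS)oxy]-4-methylpent-2-en-1-yl]-5,8-diacetoxynaphthalene-1,4-dione
Conditions: (NH4)2Ce(NO3)6 (3 equiv), MeCN/H2O 3:1, 0 °C to rt
Reagents that add atoms: water O
Why: A second oxidative demethylation by tetravalent cerium can only take place at the remaining para-dimethoxy ring, because aryl acetates are not oxidised, and gives the quinone on the ring that carries the side chain.

Step 16
Reactants: 20 2-[(1R,2E)-1,4-bis[(TBS)oxy]-4-methylpent-2-en-1-yl]-5,8-diacetoxynaphthalene-1,4-dione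
Product: 21 2-[(1R,2E)-1,4-bis[(TBS)oxy]-4-methylpent-2-en-1-yl]-5,8-dihydroxynaphthalene-1,4-dione
Conditions: K2CO3, MeOH/THF, 0 °C, argon, 15 min; then 1 M HCl
Reagents that add atoms: none
Why: Base-mediated methanolysis (transesterification) cleaves the activated peri aryl acetates within minutes, while the silyl ethers survive and the silyloxy group at the stereocentre cannot be expelled.

Step 17
Reactants: 21 2-[(1R,2E)-1,4-bis[(TBS)oxy]-4-methylpent-2-en-1-yl]-5,8-dihydroxynaphthalene-1,4-dione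
Product: 22 5,8-dihydroxy-2-[(1R,2E)-1,4-dihydroxy-4-methylpent-2-en-1-yl]naphthalene-1,4-dione
Conditions: 48% aq. HF, MeCN, 0 °C to rt, polypropylene vessel
Reagents that add atoms: none
Why: Fluoride-mediated desilylation removes both TBS ethers under acidic conditions that naphthazarins tolerate, and the electron-poor quinone ring suppresses ionisation at the carbinol, so its configuration is kept.

Step 18
Reactants: 23 (R)-4-benzyl-1,3-oxazolidin-2-one; 24 butanoyl chloride
Product: 25 (R)-4-benzyl-3-butanoyl-1,3-oxazolidin-2-one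
Conditions: n-BuLi, THF, −78 °C; then 24, −78 to 0 °C
Reagents that add atoms: none
Why: N-Acylation of the lithiated oxazolidinone with an acid chloride is the standard preparation of an Evans imide.

Step 19
Reactants: 25 (R)-4-benzyl-3-butanoyl-1,3-oxazolidin-2-one
Product: 26 (R)-4-benzyl-3-[(2R)-2-methylbutanoyl]-1,3-oxazolidin-2-one
Conditions: NaN(SiMe3)2, THF, −78 °C; then MeI, −78 °C; minor diastereomer removed by chromatography
Reagents that add atoms: iodomethane CI
Why: In this Evans asymmetric alkylation the chelated (Z)-sodium enolate is methylated on the face opposite the benzyl group, which for the (R)-auxiliary sets the new α-centre as (R).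

Step 20
Reactants: 26 (R)-4-benzyl-3-[(2R)-2-methylbutanoyl]-1,3-oxazolidin-2-one
Product: 28 (R)-2-methylbutanoic acid, via peroxy acid 27 (not isolated)
Conditions: LiOH, 30% H2O2, THF/H2O 3:1, 0 °C; then aq. Na2SO3; then HCl to pH 2
Reagents that add atoms: hydrogen peroxide OO
Why: Hydroperoxide cleaves the exocyclic imide carbonyl selectively (auxiliary cleavage with LiOOH) to the peroxy acid, which sulfite reduces to the acid without epimerisation while the auxiliary is released.

Step 21
Reactants: 22 5,8-dihydroxy-2-[(1R,2E)-1,4-dihydroxy-4-methylpent-2-en-1-yl]naphthalene-1,4-dione; 28 (R)-2-methylbutanoic acid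
Product: 29 (1R,2E)-1-(5,8-dihydroxy-1,4-dioxo-1,4-dihydronaphthalen-2-yl)-4-hydroxy-4-methylpent-2-en-1-yl (2R)-2-methylbutanoate
Conditions: DCC, 4-(dimethylamino)pyridine (0.1 equiv), CH2Cl2, 0 °C to rt, argon, dark
Reagents that add atoms: none
Why: Steglich esterification acylates only the secondary allylic alcohol, as in the acylation of shikonin, because the tertiary alcohol is too hindered and the peri-phenols are tied up in hydrogen bonds to the quinone carbonyls, and neither stereocentre is touched.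

## Compound list

1 | 1,5-dihydroxynaphthalene | Oc1cccc2c(O)cccc12 | starting material
2 | 1,5-dimethoxynaphthalene | COc1cccc2c(OC)cccc12 | intermediate
3 | 4,8-dibromo-1,5-dimethoxynaphthalene | COc1ccc(Br)c2c(OC)ccc(Br)c12 | intermediate
4 | 1,4,5,8-tetramethoxynaphthalene | COc1ccc(OC)c2c(OC)ccc(OC)c12 | intermediate
5 | N,N-dimethyl-1-(1,4,5,8-tetramethoxynaphthalen-2-yl)methaniminium chloride | C[N+](C)=Cc1cc(OC)c2c(OC)ccc(OC)c2c1OC.[Cl-] | intermediate
6 | 1,4,5,8-tetramethoxynaphthalene-2-carbaldehyde | O=Cc1cc(OC)c2c(OC)ccc(OC)c2c1OC | intermediate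
7 | racemic 1-(1,4,5,8-tetramethoxynaphthalen-2-yl)ethan-1-ol | CC(O)c1cc(OC)c2c(OC)ccc(OC)c2c1OC | intermediate
8 | 1-(1,4,5,8-tetramethoxynaphthalen-2-yl)ethan-1-one | CC(=O)c1cc(OC)c2c(OC)ccc(OC)c2c1OC | intermediate
9 | methyl 2-hydroxy-2-methylpropanoate | COC(=O)C(C)(C)O | starting material
10 | methyl 2-[(tert-butyldimethylsilyl)oxy]-2-methylpropanoate | COC(=O)C(C)(C)O[Si](C)(C)C(C)(C)C | intermediate
11 | 2-[(tert-butyldimethylsilyl)oxy]-2-methylpropanal | O=CC(C)(C)O[Si](C)(C)C(C)(C)C | intermediate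
12 | racemic 4-[(tert-butyldimethylsilyl)oxy]-3-hydroxy-4-methyl-1-(1,4,5,8-tetramethoxynaphthalen-2-yl)pentan-1-one | CC(C)(O[Si](C)(C)C(C)(C)C)C(O)CC(=O)c1cc(OC)c2c(OC)ccc(OC)c2c1OC | intermediate
13 | racemic 2-[(tert-butyldimethylsilyl)oxy]-2-methyl-5-oxo-5-(1,4,5,8-tetramethoxynaphthalen-2-yl)pentan-3-yl methanesulfonate | CC(C)(O[Si](C)(C)C(C)(C)C)C(OS(C)(=O)=O)CC(=O)c1cc(OC)c2c(OC)ccc(OC)c2c1OC | intermediate
14 | (2E)-4-[(tert-butyldimethylsilyl)oxy]-4-methyl-1-(1,4,5,8-tetramethoxynaphthalen-2-yl)pent-2-en-1-one | CC(C)(O[Si](C)(C)C(C)(C)C)/C=C/C(=O)c1cc(OC)c2c(OC)ccc(OC)c2c1OC | intermediate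
15 | (1R,2E)-4-[(tert-butyldimethylsilyl)oxy]-4-methyl-1-(1,4,5,8-tetramethoxynaphthalen-2-yl)pent-2-en-1-ol | O[C@H](/C=C/C(C)(C)O[Si](C)(C)C(C)(C)C)c1cc(OC)c2c(OC)ccc(OC)c2c1OC | intermediate
16 | 2-[(1R,2E)-1,4-bis[(tert-butyldimethylsilyl)oxy]-4-methylpent-2-en-1-yl]-1,4,5,8-tetramethoxynaphthalene | CC(C)(C)[Si](C)(C)O[C@H](/C=C/C(C)(C)O[Si](C)(C)C(C)(C)C)c1cc(OC)c2c(OC)ccc(OC)c2c1OC | intermediate
17 | 6-[(1R,2E)-1,4-bis[(tert-butyldimethylsilyl)oxy]-4-methylpent-2-en-1-yl]-5,8-dimethoxynaphthalene-1,4-dione | CC(C)(C)[Si](C)(C)O[C@H](/C=C/C(C)(C)O[Si](C)(C)C(C)(C)C)c1cc(OC)c2C(=O)C=CC(=O)c2c1OC | intermediate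
18 | 6-[(1R,2E)-1,4-bis[(tert-butyldimethylsilyl)oxy]-4-methylpent-2-en-1-yl]-5,8-dimethoxynaphthalene-1,4-diol | CC(C)(C)[Si](C)(C)O[C@H](/C=C/C(C)(C)O[Si](C)(C)C(C)(C)C)c1cc(OC)c2c(O)ccc(O)c2c1OC | intermediate
19 | 6-[(1R,2E)-1,4-bis[(tert-butyldimethylsilyl)oxy]-4-methylpent-2-en-1-yl]-5,8-dimethoxynaphthalene-1,4-diyl diacetate | CC(C)(C)[Si](C)(C)O[C@H](/C=C/C(C)(C)O[Si](C)(C)C(C)(C)C)c1cc(OC)c2c(OC(C)=O)ccc(OC(C)=O)c2c1OC | intermediate
20 | 2-[(1R,2E)-1,4-bis[(tert-butyldimethylsilyl)oxy]-4-methylpent-2-en-1-yl]-5,8-diacetoxynaphthalene-1,4-dione | CC(C)(C)[Si](C)(C)O[C@H](/C=C/C(C)(C)O[Si](C)(C)C(C)(C)C)C1=CC(=O)c2c(OC(C)=O)ccc(OC(C)=O)c2C1=O | intermediate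
21 | 2-[(1R,2E)-1,4-bis[(tert-butyldimethylsilyl)oxy]-4-methylpent-2-en-1-yl]-5,8-dihydroxynaphthalene-1,4-dione | CC(C)(C)[Si](C)(C)O[C@H](/C=C/C(C)(C)O[Si](C)(C)C(C)(C)C)C1=CC(=O)c2c(O)ccc(O)c2C1=O | intermediate
22 | 5,8-dihydroxy-2-[(1R,2E)-1,4-dihydroxy-4-methylpent-2-en-1-yl]naphthalene-1,4-dione | O[C@H](/C=C/C(C)(C)O)C1=CC(=O)c2c(O)ccc(O)c2C1=O | intermediate
23 | (R)-4-benzyl-1,3-oxazolidin-2-one | O=C1OC[C@@H](Cc2ccccc2)N1 | starting material
24 | butanoyl chloride | CCCC(Cl)=O | starting material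
25 | (R)-4-benzyl-3-butanoyl-1,3-oxazolidin-2-one | CCCC(=O)N1C(=O)OC[C@H]1Cc1ccccc1 | intermediate
26 | (R)-4-benzyl-3-[(2R)-2-methylbutanoyl]-1,3-oxazolidin-2-one | CC[C@@H](C)C(=O)N1C(=O)OC[C@H]1Cc1ccccc1 | intermediate
27 | (R)-2-methylbutaneperoxoic acid | CC[C@@H](C)C(=O)OO | intermediate
28 | (R)-2-methylbutanoic acid | CC[C@@H](C)C(O)=O | intermediate
29 | (1R,2E)-1-(5,8-dihydroxy-1,4-dioxo-1,4-dihydronaphthalen-2-yl)-4-hydroxy-4-methylpent-2-en-1-yl (2R)-2-methylbutanoate | CC[C@@H](C)C(=O)O[C@H](/C=C/C(C)(C)O)C1=CC(=O)c2c(O)ccc(O)c2C1=O | target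

## Summary and risks

Total steps: 21. Longest linear sequence: 16 (steps 1–6, 9–17, 21). The side branches are steps 7–8 (aldehyde 11) and steps 18–20 (acid 28).

The three steps most likely to fail:

Step 11. An aryl alkenyl ketone offers two unsaturated substituents, so the CBS reduction may give only moderate enantiomeric excess.

Step 15. The second oxidation has to take place on a hindered ring next to two acetoxy groups and could be slow or cost a silyl ether. The fallback sets out from 17 and comes back at 21. Oxidation of 17 with AgO (divalent silver) and 6 M HNO3 in 1,4-dioxane at rt for a few minutes gives the naphthalene-1,4,5,8-tetrone F1. Immediate reduction of it with aqueous Na2S2O4 gives naphthazarin 21, so that 18, 19 and 20 are bypassed.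

Step 21. The free naphthazarin is sensitive to the nucleophilic catalyst, and some phenol acylation may compete. The fallback sets out from 20 and comes back at 29. Desilylation of 20 with 48% aq. HF in MeCN gives the diacetoxyquinone diol F2, whose phenols are still masked. Esterification with 28 (DCC, 4-(dimethylamino)pyridine, CH2Cl2, 0 °C) gives the diacetoxyquinone ester F3. Neutral cleavage of the two aryl acetates (NH4OAc, aqueous MeOH, rt) then gives 29.

## Further compounds

F1 | step 15 | 2-[(1R,2E)-1,4-bis[(tert-butyldimethylsilyl)oxy]-4-methylpent-2-en-1-yl]naphthalene-1,4,5,8-tetrone | CC(C)(C)[Si](C)(C)O[C@H](/C=C/C(C)(C)O[Si](C)(C)C(C)(C)C)C1=CC(=O)C2=C(C1=O)C(=O)C=CC2=O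
F2 | step 21 | 5,8-diacetoxy-2-[(1R,2E)-1,4-dihydroxy-4-methylpent-2-en-1-yl]naphthalene-1,4-dione | O[C@H](/C=C/C(C)(C)O)C1=CC(=O)c2c(OC(C)=O)ccc(OC(C)=O)c2C1=O
F3 | step 21 | (1R,2E)-1-(5,8-diacetoxy-1,4-dioxo-1,4-dihydronaphthalen-2-yl)-4-hydroxy-4-methylpent-2-en-1-yl (2R)-2-methylbutanoate | CC[C@@H](C)C(=O)O[C@H](/C=C/C(C)(C)O)C1=CC(=O)c2c(OC(C)=O)ccc(OC(C)=O)c2C1=O
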